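X has one way in, from G, and one way out, to Q, so the question is how much of it stands at the end in each of these flasks:

| flask | G | temperature | time |
|---|---|---|---|
| south-west | 0.59 M | 80 °C | 6.0 d |
| south | 0.59 M | 30 °C | 6.0 d |
| north-west | 0.59 M | 55 °C | 6.0 d |
| north-east | 0.59 M | 5 °C | 6.0 d |

    G → L (k1 = 4.9 × 10⁻⁶ /s, Ea1 = 115 kJ/mol)
    X → Q (k2 = 7.8 × 10⁻⁶ /s, Ea2 = 117 kJ/mol)
    G → J (k3 = 1.3 × 10⁻⁸ /s, Ea3 = 130 kJ/mol)
    G → X (k4 = 5.2 × 10⁻⁵ /s, Ea4 = 123 kJ/mol)
    G → D (k5 = 2.2 × 10⁻⁵ /s, Ea5 = 117 kJ/mol)
    D ⇌ E (K6 = 1.7, k6 = 2.2 × 10⁻⁶ /s, Ea6 = 127 kJ/mol, ΔH6 = −21.0 kJ/mol)
    L ⇌ Z (K7 = 1.4, k7 = 2.0 × 10⁻⁶ /s, Ea7 = 112 kJ/mol, ΔH7 = −33.0 kJ/mol)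
    (constants at 80 °C)

- at 80 °C the constants are as listed, elsewhere as the activation energies and enthalpies make them

- the flask that comes out highest in amount of X, in percent of the G charged, or "all alike" when all lie within 1.5 percentage points (south-west / south / north-west / north-east / all alike)
- X at the end, in percent of the G charged, south-west
- X at the end, in percent of the G charged, south
- X at the end, in percent of the G charged, north-west
- X at the end, in percent of the G charged, north-east

Two chemists dispute this. Let kG be the sum of the constants with which G leaves, and kX the constant with which X passes into Q.

The first chemist argues from heat. In south-west, at 80 °C, the lifetime of G, one over kG, is 3.52 h, much shorter than the time allowed. The step into X also has a higher activation energy than the steps into L and D. The share of G going to X, the selectivity towards X, is 65.9% there, and that is the first chemist's figure for X in south-west.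

The second chemist answers that X is a middle member, and that heat speeds its loss as well. For north-west the second chemist's number is 0.589: this is the peak number w, the time multiplied by the square root of kG·kX. When kG and kX are equal, X peaks at w of exactly one; when they differ, the peak comes below one. Before the peak X rises, and past it X falls.

I reckoned w by hand from the activation energies. South-west gives 12.9, south 0.0163 and north-east 2.38 × 10⁻⁴. North-west lies nearest to one on a ratio scale, so I commit to north-west, without a figure for X.

The forecast is the second chemist's side. It treats the flask as “a simple consecutive scheme” and names north-west, with 1.28% in south-west, 2.62% in south, 45.7% in north-west and 0.0335% in north-east.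

The simulation gives north-west, with 1.28%, 2.62%, 45.7% and 0.0335% in the same order, so the forecast holds within tolerance. The first chemist's view has its region on the cold side of the peak: from north-east through south to north-west, hotter flasks held more X.

South-west, at w of 12.9 against 0.589 for north-west, lost its X through the passing of X into Q. With that step struck out, south-west holds 65.9% of X instead of 1.28%, close to the first chemist's share and above the 45.7% that north-west holds with the step in place. Struck from south-west, that step is a change that turns the forecast wrong there.

A repeat of north-west at 40 °C has w of 0.0732, far below one, so its X should still be on the rising side, under the north-west figure. The simulation gives 11.4% of X, with 80.6% of G still there.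

(Its constants are invented; what happens was integrated by code.)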